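**Plan**
1. Retrosynthesis: first the two MOM ethers and the chalcone Cα=Cβ bond are cut (Claisen–Schmidt), leaving an 8-acetylchroman-3-ol. Next the C2–C3 bond of the dihydropyran ring is cut, giving an α-aryloxyisobutyric acid with an ortho CH2CHO arm. Last, O1–C2 (phenol alkylation) and the aryl–C4 bond (allyl Claisen) lead back to 2',4'-dihydroxy-6'-methoxyacetophenone.
2. Forward: ring A is bought complete. C4 arrives by O-allylation and Claisen rearrangement to the only free ortho position, C2 with both methyls by O-alkylation with 2-bromo-2-methylpropanoic acid, and C3 by cleaving the allyl group to the aldehyde. The dihydropyran ring is then closed on ring A, the chalcone arm is added, and both MOM groups are removed together.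
3. Enabling feature: C2 is a fully substituted carbon bearing the ring oxygen O1 and two methyls. A CO2H placed on C2 leaves as CO2 to give a stabilised tertiary α-aryloxy radical six atoms away from the aldehyde carbon C3, so that 6-exo closure onto C=O forms the C2–C3 bond and the C3–OH in one event.
4. Stereochemistry: the single stereocentre, (S)-C3, is created in the ring closure under control of a chiral bis(oxazoline)–chromium catalyst. The (E)-alkene comes from the thermodynamically controlled aldol dehydration.

Key step: step 6

Remark: for this new substrate class the sense of induction cannot be derived from a model, so the ligand enantiomer that gives (S)-14 is to be assigned in a pilot run against the standard from the fallback for step 6.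

**Step 1**
Reactants: 1 1-(2,4-dihydroxy-6-methoxyphenyl)ethan-1-one; 2 chloromethyl methyl ether
Product: 3 1-[2-hydroxy-6-methoxy-4-(methoxymethoxy)phenyl]ethan-1-one
Conditions: MOMCl (1.1 equiv), iPr2NEt, CH2Cl2, 0 °C to rt
Reagents that add atoms: chloromethyl methyl ether, COCCl
Why: The 2-OH is held in a hydrogen bond to the acetyl carbonyl, so the Williamson-type MOM etherification should occur at the free, more acidic 4-OH.

**Step 2**
Reactants: 3 1-[2-hydroxy-6-methoxy-4-(methoxymethoxy)phenyl]ethan-1-one; 4 allyl bromide
Product: 5 1-[2-methoxy-4-(methoxymethoxy)-6-(prop-2-en-1-yloxy)phenyl]ethan-1-one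
Conditions: allyl bromide (1.5 equiv), K2CO3, DMF, 60 °C
Reagents that add atoms: allyl bromide, C=CCBr
Why: Williamson O-allylation of the only remaining phenol, whose chelation is overcome by carbonate in warm DMF.

**Step 3**
Reactants: 5 1-[2-methoxy-4-(methoxymethoxy)-6-(prop-2-en-1-yloxy)phenyl]ethan-1-one
Product: 7 1-[2-hydroxy-6-methoxy-4-(methoxymethoxy)-3-(prop-2-en-1-yl)phenyl]ethan-1-one, via cyclohexadienone 6 (not isolated)
Conditions: N,N-diethylaniline, 190 °C, argon
Reagents that add atoms: none
Why: The aromatic Claisen rearrangement ([3,3]-sigmatropic shift) should deliver the allyl group to the only unsubstituted ortho position, and tautomerisation of dienone 6 restores the chelated phenol.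

**Step 4**
Reactants: 7 1-[2-hydroxy-6-methoxy-4-(methoxymethoxy)-3-(prop-2-en-1-yl)phenyl]ethan-1-one; 8 2-bromo-2-methylpropanoic acid
Product: 9 2-[2-acetyl-3-methoxy-5-(methoxymethoxy)-6-(prop-2-en-1-yl)phenoxy]-2-methylpropanoic acid
Conditions: 2-bromo-2-methylpropanoic acid (3 equiv), powdered NaOH (8 equiv), 2-butanone, 50 °C; then cold dilute HCl to pH 4
Reagents that add atoms: 2-bromo-2-methylpropanoic acid, CC(C)(Br)C(=O)O
Why: The phenoxide should open, at its tertiary carbon, the α-lactone formed in the flask from the α-bromo carboxylate (Bargellini-type O-alkylation), a process that tolerates hindered phenoxides and leaves the MOM ether, ketone and alkene untouched.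

**Step 5**
Reactants: 9 2-[2-acetyl-3-methoxy-5-(methoxymethoxy)-6-(prop-2-en-1-yl)phenoxy]-2-methylpropanoic acid
Product: 11 2-[2-acetyl-3-methoxy-5-(methoxymethoxy)-6-(2-oxoethyl)phenoxy]-2-methylpropanoic acid, via vicinal diol 10 (not isolated)
Conditions: OsO4 (2 mol %), NaIO4 (4 equiv), 2,6-lutidine, dioxane/H2O 3:1, rt; crude aldehyde used directly
Reagents that add atoms: osmium tetroxide, O=[Os](=O)(=O)=O; sodium periodate, [Na+].[O-]I(=O)(=O)=O
Why: Lemieux–Johnson oxidation: OsO4 dihydroxylates the only alkene and NaIO4 cleaves diol 10 and re-oxidises osmium, while 2,6-lutidine buffers the medium and the substituent on O1 prevents lactol formation by the new aldehyde.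

**Step 6**
Reactants: 11 2-[2-acetyl-3-methoxy-5-(methoxymethoxy)-6-(2-oxoethyl)phenoxy]-2-methylpropanoic acid
Product: 14 1-[(3S)-3-hydroxy-7-methoxy-5-(methoxymethoxy)-2,2-dimethyl-3,4-dihydro-2H-chromen-8-yl]ethan-1-one, via tertiary aryloxyalkyl radical 12 (not isolated), via alkylchromium dichloride 13 (not isolated)
Conditions: CrCl2 (15 mol %), one enantiomer of the indane-fused bis(oxazoline) 2,2'-(propane-2,2-diyl)bis(3a,8a-dihydro-8H-indeno[1,2-d]oxazole) (18 mol %), 4CzIPN (2,4,5,6-tetra(carbazol-9-yl)isophthalonitrile, 2 mol %), 2,4,6-collidine (1 equiv), degassed THF/MeCN, blue LEDs (450 nm), rt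
Reagents that add atoms: none
Why: Proposed new method: photoexcited 4CzIPN should oxidise the collidinium carboxylate of 11, CO2 leaves, and the tertiary α-aryloxy radical 12 at C2 is captured by ligand-bound divalent chromium to give alkylchromium species 13 (trivalent chromium), which adds to the chromium-bound aldehyde carbon C3; protonation of the chromium alkoxide and reduction of trivalent chromium by the reduced photocatalyst close both cycles, so CO2 is the only by-product. The closest known reaction type is the Nozaki–Hiyama–Kishi-type addition of radical-derived alkylchromium reagents to aldehydes, known with stoichiometric CrCl2 from redox-active esters and, under photoredox/chromium dual catalysis with bis(oxazoline) ligands, enantioselectively for allyl and α-amino radicals; α-alkoxyalkylchromium reagents also add to aldehydes, so what is new is the tertiary α-aryloxy radical taken from a free acid and the asymmetric intramolecular closure. The dihydropyran ring closes in the 6-exo-trig mode onto the C=O group, whose oxygen stays outside the ring as the C3 hydroxyl. C3 is the only stereocentre and no other stereogenic element is present, so its configuration should be set by the chiral bis(oxazoline) on chromium, which binds the aldehyde and exposes one carbonyl face to the internally delivered C2–Cr bond. The step needs chemoselection of the aldehyde over the 8-acetyl group, which the aldehyde preference of organochromium reagents, the twisted doubly ortho-oxygenated aryl ketone and the congested 5-exo alternative (it would join two fully substituted carbons) should secure; it also needs radical capture by chromium to outrun the uncatalysed radical addition to C=O, which is reversible because β-scission of the alkoxy radical regenerates the stabilised radical 12.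

**Step 7**
Reactants: 14 1-[(3S)-3-hydroxy-7-methoxy-5-(methoxymethoxy)-2,2-dimethyl-3,4-dihydro-2H-chromen-8-yl]ethan-1-one; 15 4-(methoxymethoxy)benzaldehyde
Product: 17 (2E)-1-[(3S)-3-hydroxy-7-methoxy-5-(methoxymethoxy)-2,2-dimethyl-3,4-dihydro-2H-chromen-8-yl]-3-[4-(methoxymethoxy)phenyl]prop-2-en-1-one, via β-hydroxy ketone 16 (not isolated)
Conditions: 4-(methoxymethoxy)benzaldehyde (1.3 equiv), KOH (50 % aq), MeOH, rt to 40 °C
Reagents that add atoms: 4-(methoxymethoxy)benzaldehyde, COCOc1ccc(C=O)cc1
Why: Claisen–Schmidt condensation: the methyl ketone is the only enolisable partner and E1cB dehydration of aldol 16 should give the conjugated (E)-enone, while C3 is not α to a carbonyl and no phenol ortho to the ketone is free, so neither epimerisation nor flavanone closure can occur.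

**Step 8**
Reactants: 17 (2E)-1-[(3S)-3-hydroxy-7-methoxy-5-(methoxymethoxy)-2,2-dimethyl-3,4-dihydro-2H-chromen-8-yl]-3-[4-(methoxymethoxy)phenyl]prop-2-en-1-one
Product: 18 (2E)-1-[(3S)-3,5-dihydroxy-7-methoxy-2,2-dimethyl-3,4-dihydro-2H-chromen-8-yl]-3-(4-hydroxyphenyl)prop-2-en-1-one
Conditions: HCl (3 M aq)/MeOH, 40 °C
Reagents that add atoms: none
Why: Acid-catalysed acetal methanolysis should remove both aryl MOM ethers at once; the C3 carbinol is not benzylic and so is not ionised, and the chalcone has no free ortho-phenol with which to cyclise.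

**Compound list**
1 | 1-(2,4-dihydroxy-6-methoxyphenyl)ethan-1-one | CC(=O)c1c(O)cc(O)cc1OC | starting material
2 | chloromethyl methyl ether | COCCl | starting material
3 | 1-[2-hydroxy-6-methoxy-4-(methoxymethoxy)phenyl]ethan-1-one | CC(=O)c1c(O)cc(OCOC)cc1OC | intermediate
4 | allyl bromide | C=CCBr | starting material
5 | 1-[2-methoxy-4-(methoxymethoxy)-6-(prop-2-en-1-yloxy)phenyl]ethan-1-one | CC(=O)c1c(OCC=C)cc(OCOC)cc1OC | intermediate
6 | 2-acetyl-3-methoxy-5-(methoxymethoxy)-6-(prop-2-en-1-yl)cyclohexa-2,4-dien-1-one (racemic, not isolated) | CC(=O)C1=C(OC)C=C(OCOC)C(CC=C)C1=O | intermediate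
7 | 1-[2-hydroxy-6-methoxy-4-(methoxymethoxy)-3-(prop-2-en-1-yl)phenyl]ethan-1-one | CC(=O)c1c(O)c(CC=C)c(OCOC)cc1OC | intermediate
8 | 2-bromo-2-methylpropanoic acid | CC(C)(Br)C(=O)O | starting material
9 | 2-[2-acetyl-3-methoxy-5-(methoxymethoxy)-6-(prop-2-en-1-yl)phenoxy]-2-methylpropanoic acid | CC(=O)c1c(OC(C)(C)C(=O)O)c(CC=C)c(OCOC)cc1OC | intermediate
10 | 2-[2-acetyl-6-(2,3-dihydroxypropyl)-3-methoxy-5-(methoxymethoxy)phenoxy]-2-methylpropanoic acid (racemic diol, not isolated) | CC(=O)c1c(OC(C)(C)C(=O)O)c(CC(O)CO)c(OCOC)cc1OC | intermediate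
11 | 2-[2-acetyl-3-methoxy-5-(methoxymethoxy)-6-(2-oxoethyl)phenoxy]-2-methylpropanoic acid | CC(=O)c1c(OC(C)(C)C(=O)O)c(CC=O)c(OCOC)cc1OC | intermediate
12 | 2-[2-acetyl-3-methoxy-5-(methoxymethoxy)-6-(2-oxoethyl)phenoxy]propan-2-yl radical (not isolated) | CC(=O)c1c(O[C](C)C)c(CC=O)c(OCOC)cc1OC | intermediate
13 | {2-[2-acetyl-3-methoxy-5-(methoxymethoxy)-6-(2-oxoethyl)phenoxy]propan-2-yl}chromium dichloride (trivalent chromium; bis(oxazoline) ligand not drawn; not isolated) | CC(=O)c1c(OC(C)(C)[Cr](Cl)Cl)c(CC=O)c(OCOC)cc1OC | intermediate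
14 | 1-[(3S)-3-hydroxy-7-methoxy-5-(methoxymethoxy)-2,2-dimethyl-3,4-dihydro-2H-chromen-8-yl]ethan-1-one | COc1cc(OCOC)c2c(c1C(C)=O)OC(C)(C)[C@@H](O)C2 | intermediate
15 | 4-(methoxymethoxy)benzaldehyde | COCOc1ccc(C=O)cc1 | starting material
16 | 3-hydroxy-1-[(3S)-3-hydroxy-7-methoxy-5-(methoxymethoxy)-2,2-dimethyl-3,4-dihydro-2H-chromen-8-yl]-3-[4-(methoxymethoxy)phenyl]propan-1-one (mixture at the new carbinol, not isolated) | COc1cc(OCOC)c2c(c1C(=O)CC(O)c1ccc(OCOC)cc1)OC(C)(C)[C@@H](O)C2 | intermediate
17 | (2E)-1-[(3S)-3-hydroxy-7-methoxy-5-(methoxymethoxy)-2,2-dimethyl-3,4-dihydro-2H-chromen-8-yl]-3-[4-(methoxymethoxy)phenyl]prop-2-en-1-one | COc1cc(OCOC)c2c(c1C(=O)/C=C/c1ccc(OCOC)cc1)OC(C)(C)[C@@H](O)C2 | intermediate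
18 | (2E)-1-[(3S)-3,5-dihydroxy-7-methoxy-2,2-dimethyl-3,4-dihydro-2H-chromen-8-yl]-3-(4-hydroxyphenyl)prop-2-en-1-one | COc1cc(O)c2c(c1C(=O)/C=C/c1ccc(O)cc1)OC(C)(C)[C@@H](O)C2 | target

**Totals**
Total step count: 8. Longest linear sequence: 8 steps (from compound 1; compounds 2, 4, 8 and 15 are purchased).

**Steps most likely to fail**

1. Step 6 (proposed new method). The catalyst may be sequestered as a substitution-inert carboxylate of trivalent chromium, the tertiary alkylchromium species may be protonated before it adds to the aldehyde, or the ligand may discriminate the aldehyde faces poorly. The fallback sets out from 11 and comes back at 14, keeping the C2–C3 closure but setting C3 by reagent control.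
   - Compound 11 is condensed with N-hydroxyphthalimide (N,N'-diisopropylcarbodiimide, DMAP cat., CH2Cl2) to the redox-active ester 1,3-dioxoisoindolin-2-yl 2-[2-acetyl-3-methoxy-5-(methoxymethoxy)-6-(2-oxoethyl)phenoxy]-2-methylpropanoate F1.
   - Stoichiometric CrCl2 in THF/DMF at rt (decarboxylative Nozaki–Hiyama–Kishi-type addition of a redox-active ester to an aldehyde, here intramolecular) should give racemic 1-[3-hydroxy-7-methoxy-5-(methoxymethoxy)-2,2-dimethyl-3,4-dihydro-2H-chromen-8-yl]ethan-1-one F2.
   - Dess–Martin periodinane (NaHCO3, CH2Cl2) oxidises it to 8-acetyl-7-methoxy-5-(methoxymethoxy)-2,2-dimethyl-2H-chromen-3(4H)-one F3.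
   - Corey–Bakshi–Shibata reduction with (R)-2-methyl-CBS-oxazaborolidine (15 mol %) and BH3·SMe2 (0.7 equiv) in THF at −20 °C should return (S)-14, the fully substituted C2 acting as the large group. The α-aryloxy dialkyl ketone is expected to be reduced ahead of the twisted, doubly ortho-oxygenated aryl methyl ketone.

2. Step 4. The chelated, doubly ortho-substituted phenoxide may react too slowly, while the bromo acid is consumed by hydrolysis or elimination to methacrylate. The fallback sets out from 7 and comes back at 9: a three-component Bargellini condensation of 7 with acetone and chloroform (powdered NaOH, acetone, 0 °C to rt). Here the C–O bond is made by opening a gem-dichloroepoxide generated from acetone and chloroform, a reaction known to tolerate hindered phenols. This fallback makes no new isolable compound (F0).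

3. Step 5. The electron-rich arylacetaldehyde may self-condense or be over-oxidised during the aqueous buffered oxidation and work-up, and osmium may attack the oxygenated ring. The fallback sets out from 9 and comes back at 11: ozonolysis in CH2Cl2 at −78 °C to a dye end-point (Sudan Red 7B) should give the secondary ozonide 2-[2-acetyl-3-methoxy-5-(methoxymethoxy)-6-(1,2,4-trioxolan-3-ylmethyl)phenoxy]-2-methylpropanoic acid F4. Reduction with PPh3 gives 11 under anhydrous conditions, and the solution is taken directly into step 6.

**Further compounds**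
F1 | step 6 | 1,3-dioxoisoindolin-2-yl 2-[2-acetyl-3-methoxy-5-(methoxymethoxy)-6-(2-oxoethyl)phenoxy]-2-methylpropanoate | CC(=O)c1c(OC(C)(C)C(=O)ON2C(=O)c3ccccc3C2=O)c(CC=O)c(OCOC)cc1OC
F2 | step 6 | racemic 1-[3-hydroxy-7-methoxy-5-(methoxymethoxy)-2,2-dimethyl-3,4-dihydro-2H-chromen-8-yl]ethan-1-one | COc1cc(OCOC)c2c(c1C(C)=O)OC(C)(C)C(O)C2
F3 | step 6 | 8-acetyl-7-methoxy-5-(methoxymethoxy)-2,2-dimethyl-2H-chromen-3(4H)-one | COc1cc(OCOC)c2c(c1C(C)=O)OC(C)(C)C(=O)C2
F0 | step 4 | none | none
F4 | step 5 | 2-[2-acetyl-3-methoxy-5-(methoxymethoxy)-6-(1,2,4-trioxolan-3-ylmethyl)phenoxy]-2-methylpropanoic acid | CC(=O)c1c(OC(C)(C)C(=O)O)c(CC2OCOO2)c(OCOC)cc1OC
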